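Everything rests on disconnecting the O1–C2 bond of the dihydrobenzofuran. C2 is benzylic and para to the free 4-OH of its guaiacyl ring, so acid turns it into a para-quinone methide that the C7a phenol oxygen recaptures; C3 then dictates the trans C2 configuration, whatever the carbinol configuration was. The precursor is the fully assembled trans-dibenzylbutyrolactone whose future furan ring is still open: a (1S,2R)-1,2-diarylpropane-1,3-diol masked as an acetonide, with all three phenols as MOM ethers. One acid treatment removes every protecting group, closes the ring and sets C2. C3 comes from an Evans syn-aldol; the lactone is attached by trans-selective enolate benzylation.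

Key step: step 17

Assumption: the ring that becomes C3a–C7a carries a methyl ester (later CH2Br) at the future C5 so that the lactone can be joined by enolate alkylation; simple alkylating and protecting reagents are given with SMILES in the steps and carry no compound number. Dihydrobenzofuran numbering: O1, C2, C3, C3a, C4–C7, C7a.

Step 1
Reactants: 1 methyl vanillate (methyl 4-hydroxy-3-methoxybenzoate)
Product: 2 methyl 4-(allyloxy)-3-methoxybenzoate
Conditions: allyl bromide, K2CO3, acetone, reflux
Reagents that add atoms: allyl bromide, C=CCBr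
Why: Williamson ether synthesis, in which the potassium phenoxide displaces bromide from allyl bromide by SN2 while the methyl ester is inert to K2CO3 in acetone.

Step 2
Reactants: 2 methyl 4-(allyloxy)-3-methoxybenzoate
Product: 3 methyl 3-allyl-4-hydroxy-5-methoxybenzoate
Conditions: N,N-diethylaniline, 200 °C
Reagents that add atoms: none
Why: Aromatic Claisen rearrangement, a [3,3]-sigmatropic shift that can deliver the allyl group only to the one unsubstituted ortho carbon (the future C3a) before tautomerisation restores the phenol.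

Step 3
Reactants: 3 methyl 3-allyl-4-hydroxy-5-methoxybenzoate
Product: 4 methyl 3-allyl-5-methoxy-4-(methoxymethoxy)benzoate
Conditions: MOMCl, iPr2NEt, CH2Cl2, 0 to 40 °C
Reagents that add atoms: chloromethyl methyl ether, COCCl
Why: MOM protection (O-alkylation of the phenol by the reactive chloromethyl ether) masks the future C7a oxygen with a group that survives the basic, hydride and oxidative steps and leaves only under acid.

Step 4
Reactants: 4 methyl 3-allyl-5-methoxy-4-(methoxymethoxy)benzoate
Product: 5 methyl 3-methoxy-4-(methoxymethoxy)-5-(2-oxoethyl)benzoate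
Conditions: OsO4 (2 mol %), NaIO4, 2,6-lutidine, 1,4-dioxane/H2O, rt; used crude
Reagents that add atoms: osmium tetroxide, O=[Os](=O)(=O)=O (catalytic oxygen carrier); sodium periodate, [Na+].[O-]I(=O)(=O)=O (terminal oxidant)
Why: Lemieux–Johnson oxidation, in which OsO4-catalysed dihydroxylation of the terminal alkene and periodate cleavage of the glycol give the arylacetaldehyde, the lutidine buffer keeping the medium from harming the MOM ether.

Step 5
Reactants: 5 methyl 3-methoxy-4-(methoxymethoxy)-5-(2-oxoethyl)benzoate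
Product: 6 2-[3-methoxy-5-(methoxycarbonyl)-2-(methoxymethoxy)phenyl]acetic acid
Conditions: NaClO2, NaH2PO4, 2-methyl-2-butene, t-BuOH/H2O, 0 °C to rt
Reagents that add atoms: sodium chlorite, [Na+].[O-]Cl=O
Why: Pinnick oxidation, in which chlorous acid oxidises only the aldehyde and the alkene scavenger removes hypochlorous acid before it can chlorinate the electron-rich ring.

Step 6
Reactants: 6 2-[3-methoxy-5-(methoxycarbonyl)-2-(methoxymethoxy)phenyl]acetic acid; 7 (S)-4-benzyl-2-oxazolidinone
Product: 9 methyl 3-{2-[(4S)-4-benzyl-2-oxooxazolidin-3-yl]-2-oxoethyl}-5-methoxy-4-(methoxymethoxy)benzoate, via mixed pivalic anhydride 8 (not isolated)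
Conditions: PivCl, Et3N, THF, −20 °C; then 7, LiCl, rt
Reagents that add atoms: none
Why: N-acylation through a mixed anhydride, in which the hindered pivaloyl carbonyl directs the LiCl-activated oxazolidinone to the arylacetyl carbonyl.

Step 7
Reactants: 10 vanillin
Product: 11 3-methoxy-4-(methoxymethoxy)benzaldehyde
Conditions: MOMCl, iPr2NEt, CH2Cl2, 0 °C to rt
Reagents that add atoms: chloromethyl methyl ether, COCCl
Why: MOM protection (O-alkylation of the phenol) gives an aldehyde partner that tolerates the boron enolate and hydride steps and is unmasked by the same acid as the other protecting groups.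

Step 8
Reactants: 9 methyl 3-{2-[(4S)-4-benzyl-2-oxooxazolidin-3-yl]-2-oxoethyl}-5-methoxy-4-(methoxymethoxy)benzoate; 11 3-methoxy-4-(methoxymethoxy)benzaldehyde
Product: 13 (4S)-4-benzyl-3-{(2S,3S)-3-hydroxy-2-[3-methoxy-5-(methoxycarbonyl)-2-(methoxymethoxy)phenyl]-3-[3-methoxy-4-(methoxymethoxy)phenyl]propanoyl}oxazolidin-2-one, via boron enolate 12 (not isolated)
Conditions: Bu2BOTf, iPr2NEt, CH2Cl2, −78 to 0 °C; then 11, −78 to 0 °C; then pH 7 buffer, MeOH, H2O2, 0 °C
Reagents that add atoms: none
Why: Evans syn-aldol reaction, in which the (Z)-dibutylboron enolate adds through a chair-like Zimmerman–Traxler transition state with the benzyl group of the dipole-opposed (S)-oxazolidinone blocking one enolate face, so the aryl-bearing carbon (the future C3) is set as 2S and the carbinol carbon as 3S, the latter being erased in step 17.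

Step 9
Reactants: 13 (4S)-4-benzyl-3-{(2S,3S)-3-hydroxy-2-[3-methoxy-5-(methoxycarbonyl)-2-(methoxymethoxy)phenyl]-3-[3-methoxy-4-(methoxymethoxy)phenyl]propanoyl}oxazolidin-2-one
Product: 14 (1S,2R)-2-[5-(hydroxymethyl)-3-methoxy-2-(methoxymethoxy)phenyl]-1-[3-methoxy-4-(methoxymethoxy)phenyl]propane-1,3-diol
Conditions: LiBH4 (excess), THF/MeOH, 0 °C then 45 °C
Reagents that add atoms: none
Why: Hydride reduction with reductive removal of the auxiliary, in which LiBH4 attacks the exocyclic imide carbonyl at 0 °C and on warming also reduces the methyl benzoate to the benzylic alcohol, after which the aryl-bearing stereocentre is no longer next to a carbonyl and cannot epimerise.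

Step 10
Reactants: 14 (1S,2R)-2-[5-(hydroxymethyl)-3-methoxy-2-(methoxymethoxy)phenyl]-1-[3-methoxy-4-(methoxymethoxy)phenyl]propane-1,3-diol
Product: 15 {3-methoxy-4-(methoxymethoxy)-5-[(4S,5R)-4-(3-methoxy-4-(methoxymethoxy)phenyl)-2,2-dimethyl-1,3-dioxan-5-yl]phenyl}methanol
Conditions: 2,2-dimethoxypropane, PPTS (cat.), acetone, rt; Et3N quench
Reagents that add atoms: 2,2-dimethoxypropane, COC(C)(C)OC
Why: Acid-catalysed transketalisation (acetonide formation) is thermodynamically selective for the six-membered 1,3-dioxane of the 1,3-diol, and PPTS is too weak to cleave the aryl MOM ethers or to ionise the benzylic carbinol.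

Step 11
Reactants: 15 {3-methoxy-4-(methoxymethoxy)-5-[(4S,5R)-4-(3-methoxy-4-(methoxymethoxy)phenyl)-2,2-dimethyl-1,3-dioxan-5-yl]phenyl}methanol
Product: 16 (4S,5R)-5-[5-(bromomethyl)-3-methoxy-2-(methoxymethoxy)phenyl]-4-[3-methoxy-4-(methoxymethoxy)phenyl]-2,2-dimethyl-1,3-dioxane
Conditions: CBr4, PPh3, 2,6-lutidine, CH2Cl2, 0 °C; used crude
Reagents that add atoms: carbon tetrabromide, BrC(Br)(Br)Br
Why: Appel reaction, in which PPh3/CBr4 activates the primary benzylic alcohol and bromide displaces the activated oxygen under buffered, essentially neutral conditions that spare the ketal and the MOM ethers.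

Step 12
Reactants: 17 3-(4-hydroxy-3-methoxyphenyl)propanoic acid (dihydroferulic acid)
Product: 19 3-[3-methoxy-4-(methoxymethoxy)phenyl]propanoic acid, via methoxymethyl ester 18 (not isolated)
Conditions: MOMCl (2.5 equiv), iPr2NEt, CH2Cl2, 0 °C to rt; then LiOH, THF/H2O, rt; aq. HCl to pH 4, 0 °C
Reagents that add atoms: chloromethyl methyl ether, COCCl
Why: MOM protection followed by saponification, in which MOMCl alkylates both the phenol and the carboxylate and LiOH then cleaves only the acylal-type methoxymethyl ester.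

Step 13
Reactants: 19 3-[3-methoxy-4-(methoxymethoxy)phenyl]propanoic acid; 7 (S)-4-benzyl-2-oxazolidinone
Product: 21 (S)-4-benzyl-3-{3-[3-methoxy-4-(methoxymethoxy)phenyl]propanoyl}oxazolidin-2-one, via mixed pivalic anhydride 20 (not isolated)
Conditions: PivCl, Et3N, THF, −20 °C; then 7, LiCl, rt
Reagents that add atoms: none
Why: N-acylation through a mixed anhydride, as in step 6, attaches the auxiliary that will control the lactone C4 centre.

Step 14
Reactants: 21 (S)-4-benzyl-3-{3-[3-methoxy-4-(methoxymethoxy)phenyl]propanoyl}oxazolidin-2-one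
Product: 23 benzyl (3R)-4-[(4S)-4-benzyl-2-oxooxazolidin-3-yl]-3-[3-methoxy-4-(methoxymethoxy)benzyl]-4-oxobutanoate, via sodium enolate 22 (not isolated)
Conditions: NaN(SiMe3)2, THF, −78 °C; then benzyl bromoacetate, −78 to −40 °C
Reagents that add atoms: benzyl bromoacetate, BrCC(=O)OCc1ccccc1
Why: Evans asymmetric alkylation, in which the chelated (Z)-sodium enolate is alkylated on the face opposite the benzyl group of the (S)-auxiliary, setting the future lactone C4 as R.

Step 15
Reactants: 23 benzyl (3R)-4-[(4S)-4-benzyl-2-oxooxazolidin-3-yl]-3-[3-methoxy-4-(methoxymethoxy)benzyl]-4-oxobutanoate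
Product: 25 (R)-4-[3-methoxy-4-(methoxymethoxy)benzyl]dihydrofuran-2(3H)-one, via hydroxy ester 24 (not isolated)
Conditions: NaBH4, THF/H2O, 0 °C to rt; aq. citric acid work-up
Reagents that add atoms: none
Why: Chemoselective borohydride reduction (reductive removal of the auxiliary), in which NaBH4 in aqueous THF reduces the activated imide carbonyl but not the benzyl ester, and the new primary hydroxyl closes onto that ester by 5-exo-trig lactonisation without acid that could cleave the aryl MOM ether.

Step 16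
Reactants: 25 (R)-4-[3-methoxy-4-(methoxymethoxy)benzyl]dihydrofuran-2(3H)-one; 16 (4S,5R)-5-[5-(bromomethyl)-3-methoxy-2-(methoxymethoxy)phenyl]-4-[3-methoxy-4-(methoxymethoxy)phenyl]-2,2-dimethyl-1,3-dioxane
Product: 27 (3R,4R)-3-{3-methoxy-4-(methoxymethoxy)-5-[(4S,5R)-4-(3-methoxy-4-(methoxymethoxy)phenyl)-2,2-dimethyl-1,3-dioxan-5-yl]benzyl}-4-[3-methoxy-4-(methoxymethoxy)benzyl]dihydrofuran-2(3H)-one, via lithium enolate 26 (not isolated)
Conditions: LiN(SiMe3)2, THF, −78 °C; then 16, THF/DMPU, −78 to −30 °C
Reagents that add atoms: none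
Why: Lactone enolate alkylation (SN2 at the benzylic bromide), in which the C4 arylmethyl group shields one face of the planar lithium enolate so that the new benzyl group enters anti to it and the lactone C3 centre is set as R (trans-3,4).

Step 17
Reactants: 27 (3R,4R)-3-{3-methoxy-4-(methoxymethoxy)-5-[(4S,5R)-4-(3-methoxy-4-(methoxymethoxy)phenyl)-2,2-dimethyl-1,3-dioxan-5-yl]benzyl}-4-[3-methoxy-4-(methoxymethoxy)benzyl]dihydrofuran-2(3H)-one
Product: 30 isolappaol A, via seco-isolappaol A 28 (not isolated), via para-quinone methide 29 (not isolated)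
Conditions: HCl (1.25 M in MeOH), MeOH/CH2Cl2, 0 °C to rt; NaHCO3 quench
Reagents that add atoms: none
Why: Acid-catalysed acetal exchange with methanol strips the three MOM ethers and the acetonide to give 28, whose benzylic hydroxyl is protonated and lost as water, pushed by the para 4-OH, to give the planar para-quinone methide 29 (or its O-protonated benzylic cation), which erases the carbinol configuration. The C7a phenol oxygen then adds to the exocyclic methide carbon in an intramolecular oxa-1,6-conjugate addition, a 5-exo-trig closure that forms O1–C2 and rearomatises the guaiacyl ring. The closest known reaction type is the acid-mediated cyclisation of 1-(4-hydroxyaryl)-2-(2-hydroxyaryl)propane-1,3-diols to trans-phenylcoumarans, familiar from lignin 8–5 units. The new C2 centre (S) is controlled by the existing C3 centre, since the aryl group takes the position anti to the C3 hydroxymethyl group in the envelope transition state and reversible ionisation under acid should funnel any cis isomer to the trans (2S,3R) ring. The step needs attack by the phenol and not by the primary alcohol or methanol, and no loss of H-3: the ortho phenol sits five atoms from the methide carbon, the alcohol could only form a strained oxetane, capture by methanol is reversible, and the low temperature disfavours elimination. The lactone, its two stereocentres and the free phenols should be inert to methanolic HCl at room temperature.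

Compound list
1 | methyl vanillate (methyl 4-hydroxy-3-methoxybenzoate) | COC(=O)c1ccc(O)c(OC)c1 | starting material
2 | methyl 4-(allyloxy)-3-methoxybenzoate | C=CCOc1ccc(C(=O)OC)cc1OC | intermediate
3 | methyl 3-allyl-4-hydroxy-5-methoxybenzoate | C=CCc1cc(C(=O)OC)cc(OC)c1O | intermediate
4 | methyl 3-allyl-5-methoxy-4-(methoxymethoxy)benzoate | C=CCc1cc(C(=O)OC)cc(OC)c1OCOC | intermediate
5 | methyl 3-methoxy-4-(methoxymethoxy)-5-(2-oxoethyl)benzoate | O=CCc1cc(C(=O)OC)cc(OC)c1OCOC | intermediate
6 | 2-[3-methoxy-5-(methoxycarbonyl)-2-(methoxymethoxy)phenyl]acetic acid | OC(=O)Cc1cc(C(=O)OC)cc(OC)c1OCOC | intermediate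
7 | (S)-4-benzyl-2-oxazolidinone | O=C1OC[C@H](Cc2ccccc2)N1 | starting material
8 | mixed pivalic anhydride of 6 (formed in the flask) | CC(C)(C)C(=O)OC(=O)Cc1cc(C(=O)OC)cc(OC)c1OCOC | intermediate
9 | methyl 3-{2-[(4S)-4-benzyl-2-oxooxazolidin-3-yl]-2-oxoethyl}-5-methoxy-4-(methoxymethoxy)benzoate | COCOc1c(OC)cc(C(=O)OC)cc1CC(=O)N1[C@@H](Cc2ccccc2)COC1=O | intermediate
10 | vanillin | COc1cc(C=O)ccc1O | starting material
11 | 3-methoxy-4-(methoxymethoxy)benzaldehyde | COCOc1ccc(C=O)cc1OC | intermediate
12 | (Z)-dibutylboron enolate of 9 (formed in the flask) | CCCCB(CCCC)O/C(=C\c1cc(C(=O)OC)cc(OC)c1OCOC)N1[C@@H](Cc2ccccc2)COC1=O | intermediate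
13 | (4S)-4-benzyl-3-{(2S,3S)-3-hydroxy-2-[3-methoxy-5-(methoxycarbonyl)-2-(methoxymethoxy)phenyl]-3-[3-methoxy-4-(methoxymethoxy)phenyl]propanoyl}oxazolidin-2-one | O=C(N1[C@@H](Cc2ccccc2)COC1=O)[C@@H](c1cc(C(=O)OC)cc(OC)c1OCOC)[C@H](O)c1ccc(OCOC)c(OC)c1 | intermediate
14 | (1S,2R)-2-[5-(hydroxymethyl)-3-methoxy-2-(methoxymethoxy)phenyl]-1-[3-methoxy-4-(methoxymethoxy)phenyl]propane-1,3-diol | OC[C@@H](c1cc(CO)cc(OC)c1OCOC)[C@H](O)c1ccc(OCOC)c(OC)c1 | intermediate
15 | {3-methoxy-4-(methoxymethoxy)-5-[(4S,5R)-4-(3-methoxy-4-(methoxymethoxy)phenyl)-2,2-dimethyl-1,3-dioxan-5-yl]phenyl}methanol | CC1(C)OC[C@@H](c2cc(CO)cc(OC)c2OCOC)[C@@H](c2ccc(OCOC)c(OC)c2)O1 | intermediate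
16 | (4S,5R)-5-[5-(bromomethyl)-3-methoxy-2-(methoxymethoxy)phenyl]-4-[3-methoxy-4-(methoxymethoxy)phenyl]-2,2-dimethyl-1,3-dioxane | CC1(C)OC[C@@H](c2cc(CBr)cc(OC)c2OCOC)[C@@H](c2ccc(OCOC)c(OC)c2)O1 | intermediate
17 | 3-(4-hydroxy-3-methoxyphenyl)propanoic acid (dihydroferulic acid) | COc1cc(CCC(=O)O)ccc1O | starting material
18 | methoxymethyl 3-[3-methoxy-4-(methoxymethoxy)phenyl]propanoate (formed in the flask) | COCOC(=O)CCc1ccc(OCOC)c(OC)c1 | intermediate
19 | 3-[3-methoxy-4-(methoxymethoxy)phenyl]propanoic acid | OC(=O)CCc1ccc(OCOC)c(OC)c1 | intermediate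
20 | mixed pivalic anhydride of 19 (formed in the flask) | CC(C)(C)C(=O)OC(=O)CCc1ccc(OCOC)c(OC)c1 | intermediate
21 | (S)-4-benzyl-3-{3-[3-methoxy-4-(methoxymethoxy)phenyl]propanoyl}oxazolidin-2-one | COCOc1ccc(CCC(=O)N2[C@@H](Cc3ccccc3)COC2=O)cc1OC | intermediate
22 | sodium (Z)-enolate of 21 (formed in the flask) | [Na+].[O-]/C(=C\Cc1ccc(OCOC)c(OC)c1)N1[C@@H](Cc2ccccc2)COC1=O | intermediate
23 | benzyl (3R)-4-[(4S)-4-benzyl-2-oxooxazolidin-3-yl]-3-[3-methoxy-4-(methoxymethoxy)benzyl]-4-oxobutanoate | O=C(N1[C@@H](Cc2ccccc2)COC1=O)[C@H](Cc1ccc(OCOC)c(OC)c1)CC(=O)OCc1ccccc1 | intermediate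
24 | benzyl (3R)-4-hydroxy-3-[3-methoxy-4-(methoxymethoxy)benzyl]butanoate (formed in the flask) | OC[C@H](Cc1ccc(OCOC)c(OC)c1)CC(=O)OCc1ccccc1 | intermediate
25 | (R)-4-[3-methoxy-4-(methoxymethoxy)benzyl]dihydrofuran-2(3H)-one | COCOc1ccc(C[C@H]2COC(=O)C2)cc1OC | intermediate
26 | lithium enolate of 25 (formed in the flask) | [Li+].COCOc1ccc(C[C@H]2COC([O-])=C2)cc1OC | intermediate
27 | (3R,4R)-3-{3-methoxy-4-(methoxymethoxy)-5-[(4S,5R)-4-(3-methoxy-4-(methoxymethoxy)phenyl)-2,2-dimethyl-1,3-dioxan-5-yl]benzyl}-4-[3-methoxy-4-(methoxymethoxy)benzyl]dihydrofuran-2(3H)-one (protected seco compound) | COCOc1ccc(C[C@H]2COC(=O)[C@@H]2Cc3cc(OC)c(OCOC)c(c3)[C@@H]4COC(C)(C)O[C@@H]4c5ccc(OCOC)c(OC)c5)cc1OC | intermediate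
28 | seco-isolappaol A, the ring-opened (1S,2R)-diol with free C7a phenol (formed in the flask) | COc1cc(C[C@H]2COC(=O)[C@@H]2Cc2cc(OC)c(O)c(c2)[C@H](CO)[C@@H](c2ccc(O)c(OC)c2)O)ccc1O | intermediate
29 | para-quinone methide derived from 28 (formed in the flask) | COc1cc(C[C@H]2COC(=O)[C@@H]2Cc2cc(OC)c(O)c(c2)[C@H](CO)C=C2C=CC(=O)C(OC)=C2)ccc1O | intermediate
30 | isolappaol A | COc1cc(C[C@H]2COC(=O)[C@@H]2Cc2cc(OC)c3c(c2)[C@H](CO)[C@@H](c2ccc(O)c(OC)c2)O3)ccc1O | target

Total step count: 17. Longest linear sequence: 12 steps (steps 1–6, 8–11, 16 and 17, from methyl vanillate).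

Steps most likely to fail

Step 17. The acid strength needed to cleave three aryl MOM ethers may let the benzylic cation lose H-3 (stilbene formation, which would also scramble C3), or let methanol and formaldehyde-derived electrophiles be captured irreversibly by the free phenol rings or the diol before the ring closes. The fallback separates phenol unmasking from ionisation. It sets out from 27: TMSOTf and 2,2'-bipyridyl in CH2Cl2 at 0 °C, then water, should remove the three aryl MOM groups through pyridinium-type activation of the formaldehyde acetals, a mode that should spare the ketal, and give (3R,4R)-4-(4-hydroxy-3-methoxybenzyl)-3-{4-hydroxy-3-[(4S,5R)-4-(4-hydroxy-3-methoxyphenyl)-2,2-dimethyl-1,3-dioxan-5-yl]-5-methoxybenzyl}dihydrofuran-2(3H)-one F1. This triphenol acetonide already has the free C7a and 4-OH groups, so PPTS in MeOH/CH2Cl2 at rt, an acid too weak to do more than open the dioxane and ionise the para-hydroxybenzylic carbinol, should open the ketal and close the dihydrofuran ring with acetone as the only by-product. The fallback comes back to the route at 30.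

Step 16. The electron-rich para-alkoxybenzylic bromide may ionise or decompose before it meets the enolate, and proton transfer from product to enolate may cause double alkylation or erode the trans selectivity. The fallback forms the same C–C bond by carbonyl addition and sets out from 15 and 25. Oxidation of 15 with MnO2 (CH2Cl2, rt) should give 3-methoxy-4-(methoxymethoxy)-5-[(4S,5R)-4-(3-methoxy-4-(methoxymethoxy)phenyl)-2,2-dimethyl-1,3-dioxan-5-yl]benzaldehyde F2. Addition of this stable aldehyde to lithium enolate 26 (from 25, LiN(SiMe3)2, THF, −78 °C) should give the α-(aryl)(hydroxy)methyl lactone F3, as a mixture at the new carbinol carbon, which is immaterial. Mesylation (MsCl, Et3N, CH2Cl2, 0 °C) and elimination with DBU should give the (E)-α-arylidene lactone F4. Conjugate reduction with NaBH4/NiCl2·6H2O (MeOH/THF, 0 °C), then DBU in toluene to equilibrate the α-centre to the more stable trans arrangement, comes back to the route at 27.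

Step 8. The aryl-conjugated boron enolate may add slowly and reversibly to the electron-rich, deactivated aldehyde 11, so that conversion stalls and retro-aldol during work-up erodes the enolate-face selectivity that sets C3. The fallback uses a more electrophilic aldehyde partner and restores the MOM group afterwards; it sets out from 9. Boron enolate 12, made as in step 8, is combined with purchased 4-formyl-2-methoxyphenyl acetate to give (4S)-4-benzyl-3-{(2S,3S)-3-(4-acetoxy-3-methoxyphenyl)-3-hydroxy-2-[3-methoxy-5-(methoxycarbonyl)-2-(methoxymethoxy)phenyl]propanoyl}oxazolidin-2-one F5. LiBH4 (THF/MeOH, 0 then 45 °C) should remove the auxiliary, reduce the benzoate and cleave the aryl acetate in one operation to give (1S,2R)-1-(4-hydroxy-3-methoxyphenyl)-2-[5-(hydroxymethyl)-3-methoxy-2-(methoxymethoxy)phenyl]propane-1,3-diol F6. Selective O-alkylation of the phenoxide alone (MOMCl, K2CO3, acetone, 0 °C; the three alcohols are not deprotonated) comes back to the route at 14.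

Further compounds
F1 | step 17 | (3R,4R)-4-(4-hydroxy-3-methoxybenzyl)-3-{4-hydroxy-3-[(4S,5R)-4-(4-hydroxy-3-methoxyphenyl)-2,2-dimethyl-1,3-dioxan-5-yl]-5-methoxybenzyl}dihydrofuran-2(3H)-one | COc1cc(C[C@H]2COC(=O)[C@@H]2Cc3cc(OC)c(O)c(c3)[C@@H]4COC(C)(C)O[C@@H]4c5ccc(O)c(OC)c5)ccc1O
F2 | step 16 | 3-methoxy-4-(methoxymethoxy)-5-[(4S,5R)-4-(3-methoxy-4-(methoxymethoxy)phenyl)-2,2-dimethyl-1,3-dioxan-5-yl]benzaldehyde | CC1(C)OC[C@@H](c2cc(C=O)cc(OC)c2OCOC)[C@@H](c2ccc(OCOC)c(OC)c2)O1
F3 | step 16 | (3S,4R)-3-{hydroxy[3-methoxy-4-(methoxymethoxy)-5-((4S,5R)-4-(3-methoxy-4-(methoxymethoxy)phenyl)-2,2-dimethyl-1,3-dioxan-5-yl)phenyl]methyl}-4-[3-methoxy-4-(methoxymethoxy)benzyl]dihydrofuran-2(3H)-one, trans on the lactone ring, mixture at the carbinol carbon | COCOc1ccc(C[C@H]2COC(=O)[C@@H]2C(O)c3cc(OC)c(OCOC)c(c3)[C@@H]4COC(C)(C)O[C@@H]4c5ccc(OCOC)c(OC)c5)cc1OC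
F4 | step 16 | (R,E)-3-{3-methoxy-4-(methoxymethoxy)-5-[(4S,5R)-4-(3-methoxy-4-(methoxymethoxy)phenyl)-2,2-dimethyl-1,3-dioxan-5-yl]benzylidene}-4-[3-methoxy-4-(methoxymethoxy)benzyl]dihydrofuran-2(3H)-one | COCOc1ccc(C[C@H]2COC(=O)/C2=C/c3cc(OC)c(OCOC)c(c3)[C@@H]4COC(C)(C)O[C@@H]4c5ccc(OCOC)c(OC)c5)cc1OC
F5 | step 8 | (4S)-4-benzyl-3-{(2S,3S)-3-(4-acetoxy-3-methoxyphenyl)-3-hydroxy-2-[3-methoxy-5-(methoxycarbonyl)-2-(methoxymethoxy)phenyl]propanoyl}oxazolidin-2-one | O=C(N1[C@@H](Cc2ccccc2)COC1=O)[C@@H](c1cc(C(=O)OC)cc(OC)c1OCOC)[C@H](O)c1ccc(OC(C)=O)c(OC)c1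
F6 | step 8 | (1S,2R)-1-(4-hydroxy-3-methoxyphenyl)-2-[5-(hydroxymethyl)-3-methoxy-2-(methoxymethoxy)phenyl]propane-1,3-diol | OC[C@@H](c1cc(CO)cc(OC)c1OCOC)[C@H](O)c1ccc(O)c(OC)c1
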